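## Structural features

The target is a sesquineolignan built on a 2-oxaspiro[4.5]decane in which ring B, an oxolane (O1, C2, C3, C4, C5), and ring A, a 2-methoxycyclohexa-2,5-dienone (C4, C2', C3' bearing OMe, carbonyl C4', C5', C6'), share the spiro carbon C4. C2 carries a 4-hydroxy-3-methoxyphenyl group, C3 the hydroxymethyl C9, and C5 the side-chain carbon C8, which bears a 2-methoxy-4-(3-hydroxypropyl)phenoxy group and the hydroxymethyl C10. The five contiguous stereocentres are (2S,3R,4S,5S,8S): on ring B the aryl group is trans to C9 and the C8 chain is cis to C9, and at C4 the arm C2' lies on the face of C9 and C8 and the arm C6' on the aryl face. C4 is stereogenic only because the two arms of ring A differ by the C3' methoxy group, so the arms must stay distinguishable to the last step. Fragile groups are the cross-conjugated dienone with its vinylogous ester, the free phenol para to the benzylic C2–O1 ether (ionisation towards a quinone methide), and the β-aryloxy alcohol at C8. The real difficulty is the quaternary spiro centre flanked by stereocentres at C3 and C5, with a further acyclic centre at C8 that no ring controls. The key step exploits the array O1–C5–C8(OAr)–C10: C5 carries the ring oxygen and C8 an aryloxy group next to a carbon that can be a carboxyl carbon, which is the pattern left by oxa-Michael addition of the C2 hydroxyl to a 2-aryloxyacrylate attached to C4.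

## Logic of the disconnections

**38 back to 31.** The four silyl ethers, the O–CH3 bond at C3', the C3'–O bond and the C4' carbonyl are removed in turn (38, 37, 36, 34, 32, 31). The dienone is the most fragile part and would be a second Michael acceptor, so it is built last. The gain is a ring A that is a plain cyclohexene. The demand is that the oxidants touch ring A only, and that the C3' oxygen goes onto the arm that is saturated in 31, because that choice alone carries the C4 configuration into 38.

**31 back to 29.** The C10–O silyl bond is cut and C10 is raised to the ester level (31, 30, 29). The ester is what makes C8 part of an acrylate one step earlier. The demand is a reduction that does not enolise C8 or reopen ring B.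

**29 back to 28.** The O1–C5 bond and the C8–H bond are cut. This removes ring B and two stereocentres and leaves an acyclic hydroxy acrylate whose three centres (C2, C3, C4) are already in place. The demand is that C5 and C8 be set by equilibration. Three design choices are built into 28. It is drawn as the (Z)-alkene, the isomer the olefination should favour, although either geometry feeds the same equilibrium. O9 and the phenol carry TIPS groups, so that no 1,5-silyl shift to the C2 alkoxide and no loss of the aryl silyl ether can occur under base. The C2 hydroxyl can be left free only because C5 is unmasked late, as a lactol. The configurations of 28 and 29 correspond atom by atom to those of 38.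

**28 back to 21 and 26.** The C5=C8 double bond is cut. The phosphonate half 26 carries the aryl ether and the ester; the other half is 21, the cyclic form of the C5 aldehyde, which reaches the olefination through its open form 27. The demand is an olefination that works through the small share of open aldehyde and under base too mild to move silyl groups.

**26 back to 23 and 25, then 22 and 24.** The C8–O aryl ether bond is cut (carbenoid O–H insertion). The phenol goes back to 22 by removal of one silyl group and the diazo compound to 24 by removal of N2. The demand is that the phenol be the only O–H present.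

**21 back to 19, 18 and 17.** The C5 aldehyde is masked as a dithiane (19), the O9 silyl group is removed (18) and C9 is raised to an imide carbonyl (17). C5 is carried at the aldehyde level from the start, so no oxidant is ever used beside the electron-rich benzylic alcohol. The demand is a neutral unmasking, in which the C2 hydroxyl is expected to take part (through 20).

**17 back to 13 and 15, then 14.** The C2–C3 bond is cut (aldol). This removes two stereocentres and the whole aryl unit. The demand is syn selectivity and absolute control at a carbon next to the quaternary centre, which is handed to an auxiliary rather than to the weak bias of C4.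

**13 back to 10, 9, then 6 and 7.** The N-acyl bond, the ester and then the C3–C4 bond are cut (Claisen). The quaternary centre is traded for a secondary allylic carbinol. The demand is a suprafacial shift onto a trisubstituted alkene terminus.

**6 back to 5, then 1 and 2.** The carbinol C–H bond is cut (enantioselective ketone reduction), then the bond between C4 and C5 is cut (addition of a formyl anion equivalent to a vinylogous ester).

## Other disconnections considered

Alternative 1: De Mayo photoannulation.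
- Cut: C4–C6' and C2'–C3'. Ring A is dismantled and ring B is kept.
- Forward step: irradiation of the 4-methylene oxolane A1 with the enol of 3-oxobutanal A2 would give a cyclobutanol by [2+2] addition. Retro-aldol opening would give the keto aldehyde A3, and aldol condensation of A3 would give the enone A4, the all-TBS counterpart of 32.
- In favour: C9 and C8 both sit on one face of A1, so addition to the open face would place C6' on the aryl face, as required. On control of C4 this is the equal of the Claisen transfer and needs no chiral reagent. The C4' oxygen arrives with the annulation, so no allylic C–H oxidation is needed; on that point it is better than the chosen plan.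
- Against: A1 must be made as one isomer with four stereocentres and no quaternary carbon to lock them; C3 and C5 would be α to the ring ketone from which the methylene is made and could epimerise. The aryl ethers absorb where A2 does, the benzylic C2–O1 bond is photolabile, and the head-to-tail orientation of the cycloaddition is usual but not assured.
- Comparison: the structure is approached from the opposite side (ring B first). The mechanism is a triplet diradical pathway against an anionic equilibrium. Step economy is no better, because the diosphenol sequence of steps 19 to 21 would still follow from A4.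

Alternative 2: palladium (3+2) annulation.
- Cut: O1–C5 and C3–C4.
- Forward step: zerovalent palladium would open the vinyl oxirane A6 to a π-allyl alkoxide. The alkoxide would add to the methide carbon of the quinone methide A5 (O1–C5), and the para carbon of the resulting phenolate would close onto the allyl unit (C4–C3) to give the spirodienone A7.
- In favour: it is the most convergent of the four plans. Ring A arrives as the finished methoxy dienone, so the whole ring A oxidation sequence disappears; in step economy it is clearly better than the chosen plan. It forms O1–C5 by conjugate addition of oxygen as the chosen plan does, and is its equal there.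
- Against: C3, C4 and C5 would be set in one event with little to steer them. Addition to a flexible quinone methide gives weak control of C5 against C8. The C4 configuration depends on which rotamer of the unsymmetrical phenolate cyclises. O-allylation competes with dearomatising C-allylation. A5 lacks stabilising ortho substituents and would have to be made and used in situ. The vinyl group of A7 must then be cleaved to C9 beside an electron-rich dienone.
- Comparison: shorter and more convergent, but weaker on stereocontrol. The chosen plan fixes C2, C3 and C4 by reagent or sigmatropic control and leaves only C5 and C8 to an equilibrium.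

Alternative 3: Prins–pinacol spirocyclisation.
- Cut: O1–C2, C2–C3 and C4–C5.
- Forward step: the allylic diol A8 and the silylated vanillin A9 would condense under SnCl4 to an oxocarbenium ion. The exocyclic alkene would attack it (C2–C3), and the migration of C5 from C6' to the cationic C4 would contract the oxane to the oxolane and give the spiro ketone A10.
- In favour: three bonds, ring B and the quaternary centre form in one step through an ordered chair. C5 migrates with retention, so C5 and C8 come from an acyclic diol made by standard asymmetric methods; on control of C5 and C8 this is better than the chosen plan, which relies on an equilibrium.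
- Against: the ketone of A10 sits at C6', next to the spiro carbon, not at C4'. A carbonyl transposition around ring A (dehydrogenation, epoxidation, Wharton rearrangement, oxidation) is needed before the diosphenol sequence. SnCl4 could ionise the new benzylic C2–O1 bond of the electron-rich product. A8 needs a defined tertiary carbinol and a defined exocyclic alkene geometry.
- Comparison: stronger on the quaternary centre and on C5. The mechanism is a cationic cascade against an anionic equilibrium. Step economy is equal at best, because of the longer end game.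

Key step: step 15

Assumption: ester 29 is taken to be the most stable of its four C5/C8 epimers under the equilibrating conditions of step 15; this cannot be predicted with confidence and is covered by a fallback.

Abbreviations in names: TIPS = triisopropylsilyl; TBS = tert-butyldimethylsilyl; Ar1 = 3-methoxy-4-(triisopropylsilyloxy)phenyl; Ar2O = 2-methoxy-4-[3-(tert-butyldimethylsilyloxy)propyl]phenoxy. Atom labels are those defined under Structural features.

## Route

Step 1
Reactants: 1 1,3-dithiane; 2 3-ethoxycyclohex-2-en-1-one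
Product: 5 3-(1,3-dithian-2-yl)cyclohex-2-en-1-one, via 2-lithio-1,3-dithiane 3 (not isolated), via tertiary allylic carbinol 4 (not isolated)
Conditions: n-BuLi, THF, −30 °C; 2, −78 → 0 °C; 1 M HCl, THF, rt
Reagents that add atoms: water O (carbonyl oxygen of 5 enters during hydrolysis); n-butyllithium [Li]CCCC (lithium only in 3 and 4)
Why: Stork–Danheiser sequence: 1,2-addition of the dithiane anion to the vinylogous ester, then acid-promoted loss of water and hydrolysis of the enol ether transposes the enone and puts the masked C5 aldehyde on the future C4; no stereocentre survives.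

Step 2
Reactants: 5 3-(1,3-dithian-2-yl)cyclohex-2-en-1-one
Product: 6 (1S)-3-(1,3-dithian-2-yl)cyclohex-2-en-1-ol
Conditions: (R)-2-methyl-CBS-oxazaborolidine (10 mol%), BH3·SMe2, THF, −20 °C; MeOH
Reagents that add atoms: none
Why: CBS reduction; the alkenyl flank acts as the large group, so the (R)-catalyst should deliver hydride to give the (S)-carbinol, the centre from which C4 is derived.

Step 3
Reactants: 6 (1S)-3-(1,3-dithian-2-yl)cyclohex-2-en-1-ol; 7 triethyl orthoacetate
Product: 9 ethyl 2-[(1R)-1-(1,3-dithian-2-yl)cyclohex-2-en-1-yl]acetate, via mixed ketene acetal 8 (not isolated)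
Conditions: 7 (5 equiv), EtCO2H (5 mol%), xylene, 140 °C, EtOH distilled off
Reagents that add atoms: none
Why: Johnson–Claisen rearrangement; the [3,3] shift is suprafacial across the ring, so the C3–C4 bond forms on the face that held the C–O bond and the carbinol chirality is transferred to quaternary C4 while the alkene moves to C5'=C6'.

Step 4
Reactants: 9 ethyl 2-[(1R)-1-(1,3-dithian-2-yl)cyclohex-2-en-1-yl]acetate
Product: 10 2-[(1R)-1-(1,3-dithian-2-yl)cyclohex-2-en-1-yl]acetic acid
Conditions: LiOH, THF–MeOH–H2O, 40 °C; 1 M HCl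
Reagents that add atoms: lithium hydroxide [Li+].[OH-]
Why: Ester saponification; C4 is quaternary and cannot epimerise.

Step 5
Reactants: 10 2-[(1R)-1-(1,3-dithian-2-yl)cyclohex-2-en-1-yl]acetic acid; 11 (4S)-4-benzyl-1,3-oxazolidin-2-one
Product: 13 (4S)-4-benzyl-3-{2-[(1R)-1-(1,3-dithian-2-yl)cyclohex-2-en-1-yl]acetyl}-1,3-oxazolidin-2-one, via mixed pivalic anhydride 12 (not isolated)
Conditions: t-BuCOCl, Et3N, THF, −20 °C; 11, LiCl, rt
Reagents that add atoms: pivaloyl chloride CC(C)(C)C(Cl)=O (its atoms appear only in 12)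
Why: N-acylation of the oxazolidinone through the mixed anhydride with LiCl activation; any minor C4 enantiomer left by step 2 becomes a separable diastereomer from here on.

Step 6
Reactants: 14 vanillin
Product: 15 3-methoxy-4-(triisopropylsilyloxy)benzaldehyde
Conditions: i-Pr3SiCl, imidazole, DMF, rt
Reagents that add atoms: chlorotriisopropylsilane CC(C)[Si](Cl)(C(C)C)C(C)C
Why: Phenol silylation; TIPS is chosen over TBS because the aryl silyl ether has to outlast the basic steps 14 and 15.

Step 7
Reactants: 13 (4S)-4-benzyl-3-{2-[(1R)-1-(1,3-dithian-2-yl)cyclohex-2-en-1-yl]acetyl}-1,3-oxazolidin-2-one; 15 3-methoxy-4-(triisopropylsilyloxy)benzaldehyde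
Product: 17 (4S)-4-benzyl-3-{(2S,3S)-2-[(1S)-1-(1,3-dithian-2-yl)cyclohex-2-en-1-yl]-3-hydroxy-3-Ar1-propanoyl}-1,3-oxazolidin-2-one, via (Z)-dibutylboron enolate 16 (not isolated)
Conditions: n-Bu2BOTf, i-Pr2NEt, CH2Cl2, −78 → 0 °C; 15, −78 → 0 °C; pH 7 buffer–MeOH (no peroxide, to spare the dithiane)
Reagents that add atoms: dibutylboron triflate CCCCB(CCCC)OS(=O)(=O)C(F)(F)F (boron and butyl groups only in 16)
Why: Evans syn aldol; the (Z)-boron enolate should react through a closed chair transition state on the face away from the benzyl group, which sets C3 and C2 syn and in the absolute sense fixed by the (4S)-auxiliary, independent of the weak bias of C4.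

Step 8
Reactants: 17 (4S)-4-benzyl-3-{(2S,3S)-2-[(1S)-1-(1,3-dithian-2-yl)cyclohex-2-en-1-yl]-3-hydroxy-3-Ar1-propanoyl}-1,3-oxazolidin-2-one
Product: 18 (1S,2R)-2-[(1S)-1-(1,3-dithian-2-yl)cyclohex-2-en-1-yl]-1-Ar1-propane-1,3-diol
Conditions: LiBH4, MeOH (1 equiv), THF, 0 °C
Reagents that add atoms: none
Why: Reductive cleavage of the N-acyl oxazolidinone gives the C9 primary alcohol and returns the auxiliary; removing the C9 carbonyl before any basic step closes off retro-aldol cleavage and epimerisation at C3.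

Step 9
Reactants: 18 (1S,2R)-2-[(1S)-1-(1,3-dithian-2-yl)cyclohex-2-en-1-yl]-1-Ar1-propane-1,3-diol
Product: 19 (1S,2R)-2-[(1S)-1-(1,3-dithian-2-yl)cyclohex-2-en-1-yl]-1-Ar1-3-(triisopropylsilyloxy)propan-1-ol
Conditions: i-Pr3SiCl (1.1 equiv), imidazole, DMF, 0 °C → rt
Reagents that add atoms: chlorotriisopropylsilane CC(C)[Si](Cl)(C(C)C)C(C)C
Why: Silylation selective for the primary C9 hydroxyl over the hindered benzylic C2 hydroxyl; TIPS is used because it should not shift to the C2 alkoxide in step 15.

Step 10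
Reactants: 19 (1S,2R)-2-[(1S)-1-(1,3-dithian-2-yl)cyclohex-2-en-1-yl]-1-Ar1-3-(triisopropylsilyloxy)propan-1-ol
Product: 21 (3S,4R,5S)-3-Ar1-4-[(triisopropylsilyloxy)methyl]-2-oxaspiro[4.5]dec-6-en-1-ol (lactol; both anomers), via cyclic monothioacetal 20 (not isolated)
Conditions: MeI, CaCO3, MeCN–H2O (9:1), 45 °C
Reagents that add atoms: water O; iodomethane CI (its methyl group appears only in 20)
Why: Alkylative hydrolysis of the dithiane under neutral, non-oxidising conditions: S-methylation opens the dithiane to a thionium ion, which the C2 hydroxyl should trap as the five-membered O,S-acetal 20. A second S-methylation expels the thioether chain and water adds to the cyclic oxocarbenium ion, giving the lactol, the cyclic form of the C5 aldehyde.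

Step 11
Reactants: 22 dihydroconiferyl alcohol
Product: 23 4-[3-(tert-butyldimethylsilyloxy)propyl]-2-methoxyphenol
Conditions: t-BuMe2SiCl (1.05 equiv), imidazole, CH2Cl2, 0 °C
Reagents that add atoms: tert-butylchlorodimethylsilane CC(C)(C)[Si](C)(C)Cl
Why: Silylation of the primary alcohol, which should be faster than that of the hydrogen-bonded guaiacol hydroxyl.

Step 12
Reactants: 24 triethyl phosphonoacetate
Product: 25 ethyl 2-diazo-2-(diethoxyphosphoryl)acetate
Conditions: NaH, 4-acetamidobenzenesulfonyl azide, THF, 0 °C → rt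
Reagents that add atoms: 4-acetamidobenzenesulfonyl azide CC(=O)Nc1ccc(cc1)S(=O)(=O)N=[N+]=[N-]
Why: Regitz diazo transfer to the phosphonoacetate anion.

Step 13
Reactants: 23 4-[3-(tert-butyldimethylsilyloxy)propyl]-2-methoxyphenol; 25 ethyl 2-diazo-2-(diethoxyphosphoryl)acetate
Product: 26 ethyl 2-(diethoxyphosphoryl)-2-Ar2O-acetate (racemic)
Conditions: Rh2(OAc)4 (1 mol%), toluene, 80 °C
Reagents that add atoms: none
Why: O–H insertion of the rhodium carbenoid into the phenol forms the C8–O aryl ether bond; the phenol is the only O–H present, and the stereocentre formed is lost in step 14.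

Step 14
Reactants: 21 (3S,4R,5S)-3-Ar1-4-[(triisopropylsilyloxy)methyl]-2-oxaspiro[4.5]dec-6-en-1-ol (lactol); 26 ethyl 2-(diethoxyphosphoryl)-2-Ar2O-acetate
Product: 28 ethyl (2Z)-2-Ar2O-3-{(1S)-1-[(1S,2R)-1-hydroxy-1-Ar1-3-(triisopropylsilyloxy)propan-2-yl]cyclohex-2-en-1-yl}prop-2-enoate, via open-chain hydroxy aldehyde 27 (not isolated)
Conditions: LiCl, DBU, MeCN, rt → 45 °C
Reagents that add atoms: none
Why: Horner–Wadsworth–Emmons olefination under Masamune–Roush conditions; the lactol opens under the basic conditions to hydroxy aldehyde 27, which is the species that reacts. The ester should settle trans to the quaternary carbon, giving the (Z)-alkene, and neither the alkene geometry nor any early ring closure matters for step 15.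

Step 15
Reactants: 28 ethyl (2Z)-2-Ar2O-3-{(1S)-1-[(1S,2R)-1-hydroxy-1-Ar1-3-(triisopropylsilyloxy)propan-2-yl]cyclohex-2-en-1-yl}prop-2-enoate
Product: 29 ethyl (2R)-2-Ar2O-2-{(1S,3S,4R,5S)-3-Ar1-4-[(triisopropylsilyloxy)methyl]-2-oxaspiro[4.5]dec-6-en-1-yl}acetate, i.e. (2S,3R,4S,5S,8R) in the target labels
Conditions: KOt-Bu (0.2 equiv), t-BuOH–THF (1:10), 0 °C → rt until the isomer composition no longer changes; AcOH
Reagents that add atoms: none
Why: Catalytic tert-butoxide converts the C2 hydroxyl into its alkoxide, which adds to C5, the β-carbon of the 2-aryloxyacrylate, and the ester enolate so formed is protonated at C8 by tert-butanol. The closest known reaction type is the olefination–oxa-Michael closure used for C-glycosides and 2,5-disubstituted oxolanes, here with an α-aryloxy acrylate as acceptor. Ring B (O1, C2, C3, C4, C5) closes in the 5-exo-trig mode, helped by the quaternary C4 in the tether. C5 is controlled by the retro-Michael equilibrium: both alkene isomers of 28 and both C5 epimers interconvert through the open alkoxide, and the mixture should drain into the oxolane whose C8 chain is trans to the C2 aryl group and cis to C9, as the fixed centres C2, C3 and C4 decide. C8 is controlled by reversible enolisation of the α-aryloxy ester, the preferred arrangement next to C5 being the one that opposes the C8–O and C5–O1 dipoles. The step needs chemoselectivity, and the substrate secures it: ring A is a plain cyclohexene with no second acceptor, the C2 hydroxyl is the only free one, the TIPS group on O9 should not migrate, and lactonisation onto the ester would need a seven-membered ring. That 29 is the thermodynamic sink is the assumption stated before the steps.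

Step 16
Reactants: 29 ethyl (2R)-2-Ar2O-2-{(1S,3S,4R,5S)-3-Ar1-4-[(triisopropylsilyloxy)methyl]-2-oxaspiro[4.5]dec-6-en-1-yl}acetate
Product: 30 (2S)-2-Ar2O-2-{(1S,3S,4R,5S)-3-Ar1-4-[(triisopropylsilyloxy)methyl]-2-oxaspiro[4.5]dec-6-en-1-yl}ethan-1-ol
Conditions: i-Bu2AlH (3 equiv), CH2Cl2, −78 → −20 °C; aq. potassium sodium tartrate
Reagents that add atoms: none
Why: Ester reduction to the C10 alcohol under non-basic conditions; once C10 is an alcohol, C8 can no longer enolise and ring B can no longer open, so both new centres are locked (the descriptor at C8 changes to S by the sequence rule only).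

Step 17
Reactants: 30 (2S)-2-Ar2O-2-{(1S,3S,4R,5S)-3-Ar1-4-[(triisopropylsilyloxy)methyl]-2-oxaspiro[4.5]dec-6-en-1-yl}ethan-1-ol
Product: 31 (1S,3S,4R,5S)-1-[(1S)-1-Ar2O-2-(tert-butyldimethylsilyloxy)ethyl]-3-Ar1-4-[(triisopropylsilyloxy)methyl]-2-oxaspiro[4.5]dec-6-ene
Conditions: t-BuMe2SiCl, imidazole, DMF, rt
Reagents that add atoms: tert-butylchlorodimethylsilane CC(C)(C)[Si](C)(C)Cl
Why: Silylation of the primary C10 hydroxyl, so that no free hydroxyl faces the oxidations of ring A.

Step 18
Reactants: 31 (1S,3S,4R,5S)-1-[(1S)-1-Ar2O-2-(tert-butyldimethylsilyloxy)ethyl]-3-Ar1-4-[(triisopropylsilyloxy)methyl]-2-oxaspiro[4.5]dec-6-ene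
Product: 32 (1S,3S,4R,5S)-1-[(1S)-1-Ar2O-2-(tert-butyldimethylsilyloxy)ethyl]-3-Ar1-4-[(triisopropylsilyloxy)methyl]-2-oxaspiro[4.5]dec-6-en-8-one
Conditions: Rh2(cap)4 (cap = caprolactamate, 1 mol%), t-BuOOH (70% aq.), K2CO3, CH2Cl2, rt
Reagents that add atoms: tert-butyl hydroperoxide CC(C)(C)OO
Why: Allylic C–H oxidation by tert-butylperoxyl radicals; C4' is the only allylic CH2 because C4 is quaternary, and capture of the allyl radical at the unhindered C4' end should give the 4,4-disubstituted enone with the alkene still at C5'=C6'.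

Step 19
Reactants: 32 (1S,3S,4R,5S)-1-[(1S)-1-Ar2O-2-(tert-butyldimethylsilyloxy)ethyl]-3-Ar1-4-[(triisopropylsilyloxy)methyl]-2-oxaspiro[4.5]dec-6-en-8-one
Product: 34 (1S,3S,4R,5S)-1-[(1S)-1-Ar2O-2-(tert-butyldimethylsilyloxy)ethyl]-3-Ar1-9-hydroxy-4-[(triisopropylsilyloxy)methyl]-2-oxaspiro[4.5]dec-6-en-8-one (α'-hydroxy enone; OH on C3'; both epimers), via silyl dienol ether 33 (not isolated)
Conditions: LiN(SiMe3)2, Me3SiCl, THF, −78 °C; m-CPBA, NaHCO3, CH2Cl2, −20 °C; aq. citric acid
Reagents that add atoms: 3-chloroperbenzoic acid OOC(=O)c1cccc(Cl)c1; chlorotrimethylsilane C[Si](C)(C)Cl (silicon only in 33)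
Why: Rubottom oxidation; C3' holds the only enolisable hydrogens of the enone (C4 blocks the γ side), the cross-conjugated silyl dienol ether is epoxidised at its electron-rich enol ether bond, and the C3' configuration is irrelevant because step 20 erases it.

Step 20
Reactants: 34 α'-hydroxy enone (9-hydroxy derivative of 32)
Product: 36 (1S,3S,4R,5S)-1-[(1S)-1-Ar2O-2-(tert-butyldimethylsilyloxy)ethyl]-3-Ar1-7-hydroxy-4-[(triisopropylsilyloxy)methyl]-2-oxaspiro[4.5]deca-6,9-dien-8-one (diosphenol), via 1,2-dione 35 (not isolated)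
Conditions: Dess–Martin periodinane, NaHCO3, CH2Cl2, 0 °C → rt
Reagents that add atoms: none
Why: Oxidation of the α-hydroxy ketone to the 1,2-dione, which can enolise only towards C2' and so gives the cross-conjugated diosphenol; the oxygen now sits on the arm that was the CH2 arm of 9, which is what fixes the C4 configuration of the target.

Step 21
Reactants: 36 diosphenol
Product: 37 (1S,3S,4R,5S)-1-[(1S)-1-Ar2O-2-(tert-butyldimethylsilyloxy)ethyl]-3-Ar1-7-methoxy-4-[(triisopropylsilyloxy)methyl]-2-oxaspiro[4.5]deca-6,9-dien-8-one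
Conditions: Me3SiCHN2, MeOH–toluene (1:4), 0 °C → rt
Reagents that add atoms: (trimethylsilyl)diazomethane C[Si](C)(C)C=[N+]=[N-]
Why: O-methylation of the acidic diosphenol hydroxyl without base, so that no aryl silyl ether is cleaved and no phenol can be methylated by mistake.

Step 22
Reactants: 37 silylated methoxy dienone
Product: 38 (1S,3S,4R,5S)-1-[(1S)-2-hydroxy-1-[4-(3-hydroxypropyl)-2-methoxyphenoxy]ethyl]-3-(4-hydroxy-3-methoxyphenyl)-4-(hydroxymethyl)-7-methoxy-2-oxaspiro[4.5]deca-6,9-dien-8-one (CNP0252711.1)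
Conditions: Bu4NF, AcOH (1:1), THF, 0 °C → rt
Reagents that add atoms: none
Why: Fluoride cleavage of the two TBS and two TIPS ethers (one of them aryl); acetic acid buffering keeps the phenol, the benzylic C2–O1 ether and the dienone away from basic conditions.

## Compound list

1 | 1,3-dithiane | C1CSCSC1 | starting material
2 | 3-ethoxycyclohex-2-en-1-one | CCOC1=CC(=O)CCC1 | starting material
3 | 2-lithio-1,3-dithiane | [Li]C1SCCCS1 | intermediate
4 | 1-(1,3-dithian-2-yl)-3-ethoxycyclohex-2-en-1-ol (racemic; lithium alkoxide in the flask) | CCOC1=CC(O)(CCC1)C1SCCCS1 | intermediate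
5 | 3-(1,3-dithian-2-yl)cyclohex-2-en-1-one | O=C1C=C(CCC1)C1SCCCS1 | intermediate
6 | (1S)-3-(1,3-dithian-2-yl)cyclohex-2-en-1-ol | O[C@@H]1C=C(CCC1)C1SCCCS1 | intermediate
7 | triethyl orthoacetate | CCOC(C)(OCC)OCC | starting material
8 | 2-[(3S)-3-(1-ethoxyethenyloxy)cyclohex-1-en-1-yl]-1,3-dithiane | CCOC(=C)O[C@@H]1C=C(CCC1)C1SCCCS1 | intermediate
9 | ethyl 2-[(1R)-1-(1,3-dithian-2-yl)cyclohex-2-en-1-yl]acetate | C1CCC=C[C@]1(C2SCCCS2)CC(=O)OCC | intermediate
10 | 2-[(1R)-1-(1,3-dithian-2-yl)cyclohex-2-en-1-yl]acetic acid | C1CCC=C[C@]1(C2SCCCS2)CC(=O)O | intermediate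
11 | (4S)-4-benzyl-1,3-oxazolidin-2-one | O=C1N[C@@H](Cc2ccccc2)CO1 | starting material
12 | mixed anhydride of 10 with pivalic acid | C1CCC=C[C@]1(C2SCCCS2)CC(=O)OC(=O)C(C)(C)C | intermediate
13 | (4S)-4-benzyl-3-{2-[(1R)-1-(1,3-dithian-2-yl)cyclohex-2-en-1-yl]acetyl}-1,3-oxazolidin-2-one | C1CCC=C[C@]1(C2SCCCS2)CC(=O)N2[C@@H](Cc3ccccc3)COC2=O | intermediate
14 | vanillin | COc1cc(C=O)ccc1O | starting material
15 | 3-methoxy-4-(triisopropylsilyloxy)benzaldehyde | COc1cc(C=O)ccc1O[Si](C(C)C)(C(C)C)C(C)C | intermediate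
16 | (Z)-dibutylboron enolate of 13 (C4 S) | C1CCC=C[C@]1(C2SCCCS2)/C=C(/N2[C@@H](Cc3ccccc3)COC2=O)OB(CCCC)CCCC | intermediate
17 | (4S)-4-benzyl-3-{(2S,3S)-2-[(1S)-1-(1,3-dithian-2-yl)cyclohex-2-en-1-yl]-3-hydroxy-3-Ar1-propanoyl}-1,3-oxazolidin-2-one | C1CCC=C[C@]1(C2SCCCS2)[C@H](C(=O)N2[C@@H](Cc3ccccc3)COC2=O)[C@@H](c2ccc(O[Si](C(C)C)(C(C)C)C(C)C)c(OC)c2)O | intermediate
18 | (1S,2R)-2-[(1S)-1-(1,3-dithian-2-yl)cyclohex-2-en-1-yl]-1-Ar1-propane-1,3-diol | C1CCC=C[C@]1(C2SCCCS2)[C@H](CO)[C@@H](c2ccc(O[Si](C(C)C)(C(C)C)C(C)C)c(OC)c2)O | intermediate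
19 | (1S,2R)-2-[(1S)-1-(1,3-dithian-2-yl)cyclohex-2-en-1-yl]-1-Ar1-3-(triisopropylsilyloxy)propan-1-ol | C1CCC=C[C@]1(C2SCCCS2)[C@H](CO[Si](C(C)C)(C(C)C)C(C)C)[C@@H](c2ccc(O[Si](C(C)C)(C(C)C)C(C)C)c(OC)c2)O | intermediate
20 | (3S,4R,5S)-1-{[3-(methylsulfanyl)propyl]sulfanyl}-3-Ar1-4-[(triisopropylsilyloxy)methyl]-2-oxaspiro[4.5]dec-6-ene (cyclic monothioacetal; both epimers at C1, which is C5 of the target) | C1CCC=C[C@]12[C@H](CO[Si](C(C)C)(C(C)C)C(C)C)[C@@H](c1ccc(O[Si](C(C)C)(C(C)C)C(C)C)c(OC)c1)OC2SCCCSC | intermediate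
21 | (3S,4R,5S)-3-Ar1-4-[(triisopropylsilyloxy)methyl]-2-oxaspiro[4.5]dec-6-en-1-ol (both anomers at C1, which is C5 of the target) | C1CCC=C[C@]12[C@H](CO[Si](C(C)C)(C(C)C)C(C)C)[C@@H](c1ccc(O[Si](C(C)C)(C(C)C)C(C)C)c(OC)c1)OC2O | intermediate
22 | dihydroconiferyl alcohol, 4-(3-hydroxypropyl)-2-methoxyphenol | COc1cc(CCCO)ccc1O | starting material
23 | 4-[3-(tert-butyldimethylsilyloxy)propyl]-2-methoxyphenol | COc1cc(CCCO[Si](C)(C)C(C)(C)C)ccc1O | intermediate
24 | triethyl phosphonoacetate | CCOC(=O)CP(=O)(OCC)OCC | starting material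
25 | ethyl 2-diazo-2-(diethoxyphosphoryl)acetate | CCOC(=O)C(=[N+]=[N-])P(=O)(OCC)OCC | intermediate
26 | ethyl 2-(diethoxyphosphoryl)-2-Ar2O-acetate (racemic) | CCOC(=O)C(Oc1ccc(CCCO[Si](C)(C)C(C)(C)C)cc1OC)P(=O)(OCC)OCC | intermediate
27 | (1S)-1-[(1S,2R)-1-hydroxy-1-Ar1-3-(triisopropylsilyloxy)propan-2-yl]cyclohex-2-ene-1-carbaldehyde (open-chain form of 21) | C1CCC=C[C@]1(C=O)[C@H](CO[Si](C(C)C)(C(C)C)C(C)C)[C@@H](c1ccc(O[Si](C(C)C)(C(C)C)C(C)C)c(OC)c1)O | intermediate
28 | ethyl (2Z)-2-Ar2O-3-{(1S)-1-[(1S,2R)-1-hydroxy-1-Ar1-3-(triisopropylsilyloxy)propan-2-yl]cyclohex-2-en-1-yl}prop-2-enoate (key-step precursor; 2S,3R,4S in target labels) | C1CCC=C[C@]1(/C=C(/C(=O)OCC)Oc1ccc(CCCO[Si](C)(C)C(C)(C)C)cc1OC)[C@H](CO[Si](C(C)C)(C(C)C)C(C)C)[C@@H](c1ccc(O[Si](C(C)C)(C(C)C)C(C)C)c(OC)c1)O | intermediate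
29 | ethyl (2R)-2-Ar2O-2-{(1S,3S,4R,5S)-3-Ar1-4-[(triisopropylsilyloxy)methyl]-2-oxaspiro[4.5]dec-6-en-1-yl}acetate (key-step product) | C1CCC=C[C@]12[C@H](CO[Si](C(C)C)(C(C)C)C(C)C)[C@@H](c1ccc(O[Si](C(C)C)(C(C)C)C(C)C)c(OC)c1)O[C@@H]2[C@H](C(=O)OCC)Oc1ccc(CCCO[Si](C)(C)C(C)(C)C)cc1OC | intermediate
30 | (2S)-2-Ar2O-2-{(1S,3S,4R,5S)-3-Ar1-4-[(triisopropylsilyloxy)methyl]-2-oxaspiro[4.5]dec-6-en-1-yl}ethan-1-ol | C1CCC=C[C@]12[C@H](CO[Si](C(C)C)(C(C)C)C(C)C)[C@@H](c1ccc(O[Si](C(C)C)(C(C)C)C(C)C)c(OC)c1)O[C@@H]2[C@H](CO)Oc1ccc(CCCO[Si](C)(C)C(C)(C)C)cc1OC | intermediate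
31 | (1S,3S,4R,5S)-1-[(1S)-1-Ar2O-2-(tert-butyldimethylsilyloxy)ethyl]-3-Ar1-4-[(triisopropylsilyloxy)methyl]-2-oxaspiro[4.5]dec-6-ene | C1CCC=C[C@]12[C@H](CO[Si](C(C)C)(C(C)C)C(C)C)[C@@H](c1ccc(O[Si](C(C)C)(C(C)C)C(C)C)c(OC)c1)O[C@@H]2[C@H](CO[Si](C)(C)C(C)(C)C)Oc1ccc(CCCO[Si](C)(C)C(C)(C)C)cc1OC | intermediate
32 | (1S,3S,4R,5S)-1-[(1S)-1-Ar2O-2-(tert-butyldimethylsilyloxy)ethyl]-3-Ar1-4-[(triisopropylsilyloxy)methyl]-2-oxaspiro[4.5]dec-6-en-8-one | O=C1CC[C@]2(C=C1)[C@H](CO[Si](C(C)C)(C(C)C)C(C)C)[C@@H](c1ccc(O[Si](C(C)C)(C(C)C)C(C)C)c(OC)c1)O[C@@H]2[C@H](CO[Si](C)(C)C(C)(C)C)Oc1ccc(CCCO[Si](C)(C)C(C)(C)C)cc1OC | intermediate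
33 | 8-(trimethylsilyloxy)-2-oxaspiro[4.5]deca-6,8-diene derived from 32 (silyl dienol ether, other substituents as in 32) | C[Si](C)(C)OC1=CC[C@]2(C=C1)[C@H](CO[Si](C(C)C)(C(C)C)C(C)C)[C@@H](c1ccc(O[Si](C(C)C)(C(C)C)C(C)C)c(OC)c1)O[C@@H]2[C@H](CO[Si](C)(C)C(C)(C)C)Oc1ccc(CCCO[Si](C)(C)C(C)(C)C)cc1OC | intermediate
34 | 9-hydroxy derivative of 32 (OH on C3', both epimers) | OC1C[C@]2(C=CC1=O)[C@H](CO[Si](C(C)C)(C(C)C)C(C)C)[C@@H](c1ccc(O[Si](C(C)C)(C(C)C)C(C)C)c(OC)c1)O[C@@H]2[C@H](CO[Si](C)(C)C(C)(C)C)Oc1ccc(CCCO[Si](C)(C)C(C)(C)C)cc1OC | intermediate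
35 | 2-oxaspiro[4.5]dec-6-ene-8,9-dione derived from 34 (other substituents as in 32) | O=C1C[C@]2(C=CC1=O)[C@H](CO[Si](C(C)C)(C(C)C)C(C)C)[C@@H](c1ccc(O[Si](C(C)C)(C(C)C)C(C)C)c(OC)c1)O[C@@H]2[C@H](CO[Si](C)(C)C(C)(C)C)Oc1ccc(CCCO[Si](C)(C)C(C)(C)C)cc1OC | intermediate
36 | (1S,3S,4R,5S)-1-[(1S)-1-Ar2O-2-(tert-butyldimethylsilyloxy)ethyl]-3-Ar1-7-hydroxy-4-[(triisopropylsilyloxy)methyl]-2-oxaspiro[4.5]deca-6,9-dien-8-one | OC1=C[C@]2(C=CC1=O)[C@H](CO[Si](C(C)C)(C(C)C)C(C)C)[C@@H](c1ccc(O[Si](C(C)C)(C(C)C)C(C)C)c(OC)c1)O[C@@H]2[C@H](CO[Si](C)(C)C(C)(C)C)Oc1ccc(CCCO[Si](C)(C)C(C)(C)C)cc1OC | intermediate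
37 | 7-methoxy analogue of 36 (methyl ether of the diosphenol) | COC1=C[C@]2(C=CC1=O)[C@H](CO[Si](C(C)C)(C(C)C)C(C)C)[C@@H](c1ccc(O[Si](C(C)C)(C(C)C)C(C)C)c(OC)c1)O[C@@H]2[C@H](CO[Si](C)(C)C(C)(C)C)Oc1ccc(CCCO[Si](C)(C)C(C)(C)C)cc1OC | intermediate
38 | (1S,3S,4R,5S)-1-[(1S)-2-hydroxy-1-[4-(3-hydroxypropyl)-2-methoxyphenoxy]ethyl]-3-(4-hydroxy-3-methoxyphenyl)-4-(hydroxymethyl)-7-methoxy-2-oxaspiro[4.5]deca-6,9-dien-8-one | COC1=C[C@]2(C=CC1=O)[C@H](CO)[C@@H](c1ccc(O)c(OC)c1)O[C@@H]2[C@H](CO)Oc1ccc(CCCO)cc1OC | target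

## Step count and least certain steps

Total step count: 22. Longest linear sequence: 18 steps (steps 1 to 5, 7 to 10 and 14 to 22); step 6 and steps 11 to 13 are side branches.

**Step 15 (key step).** The equilibrium may settle on the wrong epimer at C5 or at C8, because the energy differences between oxolane epimers next to the spiro centre are small: the C8 chain must lie cis to C9 and next to the saturated arm C2'. The deactivated, hindered acceptor may also close slowly. The fallback sets out from 21 and returns at 29. Lactol 21 is oxidised (TEMPO, PhI(OAc)2) to the spiro lactone F1. Addition of the lithium enolate of ethyl acetate (lithium diisopropylamide, THF, −78 °C) gives the hemiketal F2. Ionic reduction (Et3SiH, BF3·OEt2, CH2Cl2, −78 °C) gives the oxolanyl acetate F3; here hydride, not the carbon chain, is delivered to the oxocarbenium ion and should enter anti to C9, leaving the chain cis to C9. Enolate hydroxylation (KN(SiMe3)2, 2-(phenylsulfonyl)-3-phenyloxaziridine) gives the (8S)-α-hydroxy ester F4, separated from its epimer. Mitsunobu etherification with phenol 23 (PPh3, diisopropyl azodicarboxylate) inverts C8 and gives 29.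

**Step 18.** Hydrogen abstraction may stray to the benzylic C2–H of ring B or to the benzylic CH2 of the propyl chain, and the allyl radical may be captured at C6', giving the transposed enone; both follow from the low selectivity of peroxyl radicals. The fallback sets out from 31 and returns at 32. The singlet oxygen ene reaction (O2, light, tetraphenylporphyrin, CH2Cl2) can take hydrogen only from C4' and gives the allylic hydroperoxide F5. Reduction with PPh3 gives the C6' allylic alcohol F6. A 1,3-transposition with O3ReOSiPh3 (heptavalent rhenium) moves the hydroxyl to the less hindered C4', giving the allylic alcohol F7. Dess–Martin oxidation gives 32.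

**Step 14.** The olefination may stall, because the lactol with its gem-disubstituted ring offers little open aldehyde and that aldehyde is neopentyl. The fallback sets out from 19 and returns at 28. The C2 hydroxyl is capped (Et3SiOTf, 2,6-lutidine) to give the triethylsilyl ether F8. Dithiane hydrolysis (MeI, CaCO3) gives the free aldehyde F9. Olefination with 26 (NaH, THF) gives the silylated acrylate F10. Selective removal of the secondary triethylsilyl group (AcOH–THF–H2O) gives 28.

**Step 7.** Addition of the crowded boron enolate (its α-carbon stands next to the quaternary centre that bears the dithiane) to an electron-rich aldehyde may be slow, and forcing it may erode the syn selectivity. The fallback sets out from 9 and returns at 18. The smaller lithium enolate of 9 (lithium diisopropylamide, THF, −78 °C) is added to 15 to give the β-hydroxy ester F11 under substrate control, with separation of diastereomers. Material with the wrong C2 configuration is converged by Dess–Martin oxidation to the β-keto ester F12 and chelation-controlled reduction with Zn(BH4)2 back to syn F11. LiAlH4 reduction of F11 gives diol 18.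

**Step 3.** At 140 °C with acid the allylic carbinol may eliminate to a diene, and the crowded terminus bearing the dithiane may slow the rearrangement. The fallback sets out from 6 and returns at 10. Acetylation (Ac2O, pyridine, DMAP) gives the allylic acetate F13. Ireland–Claisen rearrangement of its silyl ketene acetal (lithium diisopropylamide, Me3SiCl, Et3N, THF, −78 → 60 °C; aq. HCl) gives acid 10 directly, without ester 9.

## Further compounds

F1 | step 15 | (3S,4R,5S)-3-Ar1-4-[(triisopropylsilyloxy)methyl]-2-oxaspiro[4.5]dec-6-en-1-one (spiro lactone) | C1CCC=C[C@]12[C@H](CO[Si](C(C)C)(C(C)C)C(C)C)[C@@H](c1ccc(O[Si](C(C)C)(C(C)C)C(C)C)c(OC)c1)OC2=O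
F2 | step 15 | ethyl 2-{(3S,4R,5S)-3-Ar1-1-hydroxy-4-[(triisopropylsilyloxy)methyl]-2-oxaspiro[4.5]dec-6-en-1-yl}acetate (hemiketal, both C1 epimers) | C1CCC=C[C@]12[C@H](CO[Si](C(C)C)(C(C)C)C(C)C)[C@@H](c1ccc(O[Si](C(C)C)(C(C)C)C(C)C)c(OC)c1)OC2(O)CC(=O)OCC
F3 | step 15 | ethyl 2-{(1R,3S,4R,5S)-3-Ar1-4-[(triisopropylsilyloxy)methyl]-2-oxaspiro[4.5]dec-6-en-1-yl}acetate (C5 arranged as in 29) | C1CCC=C[C@]12[C@H](CO[Si](C(C)C)(C(C)C)C(C)C)[C@@H](c1ccc(O[Si](C(C)C)(C(C)C)C(C)C)c(OC)c1)O[C@@H]2CC(=O)OCC
F4 | step 15 | ethyl (2S)-2-hydroxy-2-{(1S,3S,4R,5S)-3-Ar1-4-[(triisopropylsilyloxy)methyl]-2-oxaspiro[4.5]dec-6-en-1-yl}acetate | C1CCC=C[C@]12[C@H](CO[Si](C(C)C)(C(C)C)C(C)C)[C@@H](c1ccc(O[Si](C(C)C)(C(C)C)C(C)C)c(OC)c1)O[C@@H]2[C@@H](C(=O)OCC)O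
F5 | step 18 | C6' hydroperoxide of 31 with the alkene moved to C4'=C5' (2-oxaspiro[4.5]dec-7-en-6-yl hydroperoxide, C6' epimers) | C1C[C@]2(C(OO)C=C1)[C@H](CO[Si](C(C)C)(C(C)C)C(C)C)[C@@H](c1ccc(O[Si](C(C)C)(C(C)C)C(C)C)c(OC)c1)O[C@@H]2[C@H](CO[Si](C)(C)C(C)(C)C)Oc1ccc(CCCO[Si](C)(C)C(C)(C)C)cc1OC
F6 | step 18 | C6' allylic alcohol corresponding to F5 (2-oxaspiro[4.5]dec-7-en-6-ol, C6' epimers) | C1C[C@]2(C(O)C=C1)[C@H](CO[Si](C(C)C)(C(C)C)C(C)C)[C@@H](c1ccc(O[Si](C(C)C)(C(C)C)C(C)C)c(OC)c1)O[C@@H]2[C@H](CO[Si](C)(C)C(C)(C)C)Oc1ccc(CCCO[Si](C)(C)C(C)(C)C)cc1OC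
F7 | step 18 | C4' allylic alcohol (2-oxaspiro[4.5]dec-6-en-8-ol, C4' epimers; other substituents as in 31) | OC1CC[C@]2(C=C1)[C@H](CO[Si](C(C)C)(C(C)C)C(C)C)[C@@H](c1ccc(O[Si](C(C)C)(C(C)C)C(C)C)c(OC)c1)O[C@@H]2[C@H](CO[Si](C)(C)C(C)(C)C)Oc1ccc(CCCO[Si](C)(C)C(C)(C)C)cc1OC
F8 | step 14 | triethylsilyl ether of 19 at the C2 oxygen | C1CCC=C[C@]1(C2SCCCS2)[C@H](CO[Si](C(C)C)(C(C)C)C(C)C)[C@@H](c2ccc(O[Si](C(C)C)(C(C)C)C(C)C)c(OC)c2)O[Si](CC)(CC)CC
F9 | step 14 | triethylsilyl ether of aldehyde 27 at the C2 oxygen | C1CCC=C[C@]1(C=O)[C@H](CO[Si](C(C)C)(C(C)C)C(C)C)[C@@H](c1ccc(O[Si](C(C)C)(C(C)C)C(C)C)c(OC)c1)O[Si](CC)(CC)CC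
F10 | step 14 | triethylsilyl ether of 28 at the C2 oxygen, (Z)-alkene | C1CCC=C[C@]1(/C=C(/C(=O)OCC)Oc1ccc(CCCO[Si](C)(C)C(C)(C)C)cc1OC)[C@H](CO[Si](C(C)C)(C(C)C)C(C)C)[C@@H](c1ccc(O[Si](C(C)C)(C(C)C)C(C)C)c(OC)c1)O[Si](CC)(CC)CC
F11 | step 7 | ethyl (2S,3S)-2-[(1S)-1-(1,3-dithian-2-yl)cyclohex-2-en-1-yl]-3-hydroxy-3-Ar1-propanoate | C1CCC=C[C@]1(C2SCCCS2)[C@H](C(=O)OCC)[C@@H](c2ccc(O[Si](C(C)C)(C(C)C)C(C)C)c(OC)c2)O
F12 | step 7 | ethyl 2-[(1S)-1-(1,3-dithian-2-yl)cyclohex-2-en-1-yl]-3-oxo-3-Ar1-propanoate (C3 epimerisable) | C1CCC=C[C@]1(C2SCCCS2)C(C(=O)OCC)C(=O)c2ccc(O[Si](C(C)C)(C(C)C)C(C)C)c(OC)c2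
F13 | step 3 | (1S)-3-(1,3-dithian-2-yl)cyclohex-2-en-1-yl acetate | CC(=O)O[C@@H]1C=C(CCC1)C1SCCCS1
A1 | alternative 1 | 4-methylene oxolane with C2, C3, C5 and C8 as in the target, all hydroxyls as TBS ethers | C=C1[C@H](CO[Si](C)(C)C(C)(C)C)[C@@H](c2ccc(O[Si](C)(C)C(C)(C)C)c(OC)c2)O[C@@H]1[C@H](CO[Si](C)(C)C(C)(C)C)Oc1ccc(CCCO[Si](C)(C)C(C)(C)C)cc1OC
A2 | alternative 1 | 3-oxobutanal as its enol, (Z)-4-hydroxybut-3-en-2-one | C(/O)=C/C(C)=O
A3 | alternative 1 | oxolane with quaternary C4 bearing formyl (C6') and 3-oxobutyl (C2' to C5') | CC(=O)CC[C@]1(C=O)[C@H](CO[Si](C)(C)C(C)(C)C)[C@@H](c2ccc(O[Si](C)(C)C(C)(C)C)c(OC)c2)O[C@@H]1[C@H](CO[Si](C)(C)C(C)(C)C)Oc1ccc(CCCO[Si](C)(C)C(C)(C)C)cc1OC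
A4 | alternative 1 | spiro enone, 2-oxaspiro[4.5]dec-6-en-8-one with all hydroxyls as TBS ethers (all-TBS counterpart of 32) | O=C1CC[C@]2(C=C1)[C@H](CO[Si](C)(C)C(C)(C)C)[C@@H](c1ccc(O[Si](C)(C)C(C)(C)C)c(OC)c1)O[C@@H]2[C@H](CO[Si](C)(C)C(C)(C)C)Oc1ccc(CCCO[Si](C)(C)C(C)(C)C)cc1OC
A5 | alternative 2 | 2-methoxy quinone methide whose methide carbon C5 bears C8, with C8 arranged as in the target | COC1=CC(=C[C@H](CO[Si](C)(C)C(C)(C)C)Oc2ccc(CCCO[Si](C)(C)C(C)(C)C)cc2OC)C=CC1=O
A6 | alternative 2 | 2-[4-(tert-butyldimethylsilyloxy)-3-methoxyphenyl]-3-vinyloxirane, aryl carbon arranged as C2 of the target | C=CC1O[C@@H]1c2ccc(O[Si](C)(C)C(C)(C)C)c(OC)c2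
A7 | alternative 2 | silylated spirodienone with vinyl on C3 | COC1=C[C@]2(C=CC1=O)[C@H](C=C)[C@@H](c1ccc(O[Si](C)(C)C(C)(C)C)c(OC)c1)O[C@@H]2[C@H](CO[Si](C)(C)C(C)(C)C)Oc1ccc(CCCO[Si](C)(C)C(C)(C)C)cc1OC
A8 | alternative 3 | allylic diol: 2-alkylidenecyclohexan-1-ol with tertiary hydroxyl on C6' and secondary hydroxyl on C5, C5 and C8 as in the target, C6' and alkene geometry left open | O[C@@H](C1(O)CCCCC1=CCO[Si](C)(C)C(C)(C)C)[C@H](CO[Si](C)(C)C(C)(C)C)Oc1ccc(CCCO[Si](C)(C)C(C)(C)C)cc1OC
A9 | alternative 3 | 4-(tert-butyldimethylsilyloxy)-3-methoxybenzaldehyde | COc1cc(C=O)ccc1O[Si](C)(C)C(C)(C)C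
A10 | alternative 3 | spiro oxolane with the ring A ketone at C6' | O=C1CCCC[C@@]12[C@H](CO[Si](C)(C)C(C)(C)C)[C@@H](c1ccc(O[Si](C)(C)C(C)(C)C)c(OC)c1)O[C@@H]2[C@H](CO[Si](C)(C)C(C)(C)C)Oc1ccc(CCCO[Si](C)(C)C(C)(C)C)cc1OC
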